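The route rests on cutting the C4–C5 bond of the 6-oxabicyclo[3.2.1]octane-7,8-dione core (target locants throughout). This bond joins the gem-dimethyl carbon C4 to the bridgehead C5, which carries O6 and the isobutyryl group and lies between two ketones. The cut reveals an achiral 3,3-diprenyl-5-isobutyrylfuran-2,4-dione enol, in which C5 is a β-diketone carbon and the two prenyl groups on C1 are enantiotopic. One catalytic, enantioselective seleniranium-triggered closure forms C4–C5, closes the cyclohexanone ring (C1–C2–C3–C4–C5–C8) across the γ-lactone and sets C1, C3 and C5 together. Selenium at C3 is then exchanged for the second prenyl group.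

Key step: step 4

Remark: locants follow the target skeleton (C1 prenyl bridgehead, C2 methylene, C3 methine, C4 gem-dimethyl carbon, C5 bridgehead bearing O6 and isobutyryl, C7 lactone carbonyl, C8 bridging ketone) and are used for the corresponding atoms of earlier compounds.
Remark: compound 7 has no hydrogen on the carbon between the lactone and ketone carbonyls, so it is a furan-2,4-dione enolized toward the acyl-bearing carbon (an enol lactone) and not a true tetronic acid; it is therefore made by ring closure directly before the key step and used unprotected.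
Assumption: the sense of induction of the chiral acid on this new substrate class cannot be predicted; the catalyst enantiomer is chosen to deliver the (1R,3R,5R) series.

Step 1
Reactants: 1 dimethyl malonate; 2 prenyl bromide (1-bromo-3-methylbut-2-ene, 2.2 equiv)
Product: 3 dimethyl 2,2-bis(3-methylbut-2-en-1-yl)propanedioate
Conditions: NaH (2.3 equiv), THF/DMF, 0 °C to rt
Reagents that add atoms: none
Why: Classical malonic ester dialkylation, in which the sodium enolate is alkylated twice at carbon by the primary allylic bromide (SN2), places both prenyl groups on the future C1 with no O-alkylation or regiochemical issue.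

Step 2
Reactants: 3 dimethyl 2,2-bis(3-methylbut-2-en-1-yl)propanedioate; 4 1-bromo-3-methylbutan-2-one (1.05 equiv)
Product: 6 methyl 3-methyl-2-oxobutyl 2,2-bis(3-methylbut-2-en-1-yl)propanedioate, via potassium half-ester salt 5 (not isolated)
Conditions: KOH (1.0 equiv), MeOH, 40 °C; evaporate, toluene azeotrope; then 4, DMF, rt
Reagents that add atoms: potassium hydroxide, [K+].[OH-]
Why: Selective monosaponification of a hindered gem-dialkyl malonate (the first carboxylate retards attack on the second ester) is followed by SN2 O-alkylation of the carboxylate with the α-bromo ketone, a fast and clean ester synthesis.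

Step 3
Reactants: 6 methyl 3-methyl-2-oxobutyl 2,2-bis(3-methylbut-2-en-1-yl)propanedioate
Product: 7 4-hydroxy-3,3-bis(3-methylbut-2-en-1-yl)-5-(2-methylpropanoyl)furan-2(3H)-one (achiral enol)
Conditions: LiN(SiMe3)2 (2.2 equiv), THF, −78 °C to 0 °C; then 1 M HCl
Reagents that add atoms: none
Why: In this Dieckmann-type intramolecular Claisen condensation, kinetic deprotonation takes place at the OCH2 group (more acidic and less hindered than the isopropyl methine), the ketone enolate closes 5-exo-trig onto the methyl ester, and deprotonation of the resulting β-diketone by the second equivalent of base drives the reaction and protects the product until the acidic quench.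

Step 4
Reactants: 7 4-hydroxy-3,3-bis(3-methylbut-2-en-1-yl)-5-(2-methylpropanoyl)furan-2(3H)-one; 8 N-(phenylseleno)phthalimide (1.1 equiv)
Product: 10 (1R,3R,5R)-4,4-dimethyl-1-(3-methylbut-2-en-1-yl)-5-(2-methylpropanoyl)-3-(phenylselanyl)-6-oxabicyclo[3.2.1]octane-7,8-dione (selenium exo at C3), via seleniranium ion 9 (not isolated)
Conditions: [3,3′-bis(2,4,6-triisopropylphenyl)-1,1′-binaphthalene-2,2′-diyl] N-(trifluoromethylsulfonyl)phosphoramide, (ArO)2P(=O)NHSO2CF3 (10 mol %, using the enantiomer that gives (1R,3R,5R)-10), toluene/CH2Cl2, 0.02 M, −40 to −20 °C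
Reagents that add atoms: none
Why: Proposed new method: the chiral acid protonates 8 and transfers PhSe+ to a prenyl alkene of 7 to give seleniranium ion 9 as an ion pair with the chiral phosphoramidate, which stays hydrogen-bonded to the enol OH, and the enol carbon C5 then opens 9 at its tertiary carbon anti to selenium while the enol proton returns to the catalyst. The closest known reactions are the racemic N-(phenylseleno)phthalimide/Lewis acid 6-endo carbocyclization of alkenyl β-dicarbonyl compounds and chiral Brønsted acid or anion-binding catalysed seleno-etherifications that work by dynamic kinetic resolution of rapidly exchanging seleniranium ions; a desymmetrizing C–C version has not been shown. The cyclohexanone ring C1–C2–C3–C4–C5–C8 closes in the 6-endo mode with Markovnikov attack at the gem-dimethyl carbon (6-endo-trig counted on the alkene), bridging the existing lactone. Selenium should exchange fast between the two enantiotopic prenyl groups and their faces, so the C–C closure inside the chiral ion pair decides which prenyl group is captured and thereby sets C1 and C5 as one unit, the bridge allowing only their cis union. C3 follows from anti opening through a chair transition state, which leaves selenium equatorial, on the face away from the O6–C7 bridge. The step needs C- over O-alkylation of the enol: O-closure and selenenylation at C5 are reversible under the acid through selenium-assisted re-ionization, whereas C–C closure at the carbon between the two ketones of 7 is the irreversible sink, and the quaternary C1 (Thorpe–Ingold effect, no competing enolization) holds both alkenes next to C5.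

Step 5
Reactants: 10 (1R,3R,5R)-4,4-dimethyl-1-(3-methylbut-2-en-1-yl)-5-(2-methylpropanoyl)-3-(phenylselanyl)-6-oxabicyclo[3.2.1]octane-7,8-dione
Product: 11 (1R,3R,5R)-4,4-dimethyl-1-(3-methylbut-2-en-1-yl)-5-(2-methylpropanoyl)-3-(prop-2-en-1-yl)-6-oxabicyclo[3.2.1]octane-7,8-dione (allyl exo at C3)
Conditions: allyltributylstannane (5 equiv, at least 1 M), AIBN (0.2 equiv in portions), degassed benzene, 80 °C
Reagents that add atoms: allyltributylstannane, C=CC[Sn](CCCC)(CCCC)CCCC
Why: In this Keck radical allylation the stannyl radical abstracts the phenylseleno group and the planar secondary C3 radical should be trapped by the stannane on the face away from the O6–C7 lactone bridge, which blocks the axial approach, so that the allyl group takes the equatorial position selenium held (net retention), while the high stannane concentration is chosen so that allyl transfer outruns β-scission of the C4–C5 bond.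

Step 6
Reactants: 11 (1R,3R,5R)-4,4-dimethyl-1-(3-methylbut-2-en-1-yl)-5-(2-methylpropanoyl)-3-(prop-2-en-1-yl)-6-oxabicyclo[3.2.1]octane-7,8-dione
Product: 12 (1R,3R,5R)-4,4-dimethyl-1,3-bis(3-methylbut-2-en-1-yl)-5-(2-methylpropanoyl)-6-oxabicyclo[3.2.1]octane-7,8-dione (target)
Conditions: second-generation Grubbs catalyst (5 mol %), 2-methylbut-2-ene/CH2Cl2, 40 °C, sealed vessel
Reagents that add atoms: 2-methylbut-2-ene, CC=C(C)C
Why: Olefin cross-metathesis of the monosubstituted allyl alkene with excess 2-methylbut-2-ene caps it as the trisubstituted prenyl group, while the prenyl group already on C1 is unreactive or exchanges degenerately and no stereocentre is touched.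

Compound list
1 | dimethyl malonate | COC(=O)CC(=O)OC | starting material
2 | prenyl bromide (1-bromo-3-methylbut-2-ene) | CC(C)=CCBr | starting material
3 | dimethyl 2,2-bis(3-methylbut-2-en-1-yl)propanedioate | COC(=O)C(CC=C(C)C)(CC=C(C)C)C(=O)OC | intermediate
4 | 1-bromo-3-methylbutan-2-one | CC(C)C(=O)CBr | starting material
5 | potassium 2-(methoxycarbonyl)-5-methyl-2-(3-methylbut-2-en-1-yl)hex-4-enoate | COC(=O)C(CC=C(C)C)(CC=C(C)C)C(=O)[O-].[K+] | intermediate (not isolated)
6 | methyl 3-methyl-2-oxobutyl 2,2-bis(3-methylbut-2-en-1-yl)propanedioate | COC(=O)C(CC=C(C)C)(CC=C(C)C)C(=O)OCC(=O)C(C)C | intermediate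
7 | 4-hydroxy-3,3-bis(3-methylbut-2-en-1-yl)-5-(2-methylpropanoyl)furan-2(3H)-one (achiral) | CC(C)C(=O)C1=C(O)C(CC=C(C)C)(CC=C(C)C)C(=O)O1 | intermediate
8 | N-(phenylseleno)phthalimide | O=C1c2ccccc2C(=O)N1[Se]c1ccccc1 | starting material
9 | (3R)-3-{[(2R)-3,3-dimethyl-1-phenylseleniran-1-ium-2-yl]methyl}-4-hydroxy-3-(3-methylbut-2-en-1-yl)-5-(2-methylpropanoyl)furan-2(3H)-one, cation paired with the catalyst anion | CC(C)C(=O)C1=C(O)[C@@](CC=C(C)C)(C[C@H]2[Se+](c3ccccc3)C2(C)C)C(=O)O1 | intermediate (not isolated)
10 | (1R,3R,5R)-4,4-dimethyl-1-(3-methylbut-2-en-1-yl)-5-(2-methylpropanoyl)-3-(phenylselanyl)-6-oxabicyclo[3.2.1]octane-7,8-dione | c1ccccc1[Se][C@@H]1C[C@@]2(CC=C(C)C)C(=O)O[C@](C(=O)C(C)C)(C2=O)C1(C)C | intermediate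
11 | (1R,3R,5R)-4,4-dimethyl-1-(3-methylbut-2-en-1-yl)-5-(2-methylpropanoyl)-3-(prop-2-en-1-yl)-6-oxabicyclo[3.2.1]octane-7,8-dione | C=CC[C@@H]1C[C@@]2(CC=C(C)C)C(=O)O[C@](C(=O)C(C)C)(C2=O)C1(C)C | intermediate
12 | (1R,3R,5R)-4,4-dimethyl-1,3-bis(3-methylbut-2-en-1-yl)-5-(2-methylpropanoyl)-6-oxabicyclo[3.2.1]octane-7,8-dione | CC(C)=CC[C@@H]1C[C@@]2(CC=C(C)C)C(=O)O[C@](C(=O)C(C)C)(C2=O)C1(C)C | target

Total step count: 6. Longest linear sequence: 6 steps (1 to 12).

Steps most likely to fail

Step 4. The chiral ion pair may discriminate poorly between the enantiotopic prenyl groups, or O-closure of the enol may persist instead of isomerizing to the carbocycle. Fallback with known chemistry: setting out from 7, the racemic closure with 8 and SnCl4 in CH2Cl2 at −78 to −20 °C (thermodynamic C-cyclization of an alkenyl β-dicarbonyl compound) should give the exo selenide as a racemate, that is 10 together with its mirror image, the (1S,3S,5S)-selenide F1. Preparative chromatography on a chiral stationary phase separates the two, and 10 rejoins the route before step 5.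

Step 5. Allyl transfer to the hindered C3 radical may be slow, which would allow β-scission of the C4–C5 bond (ring opening), simple reduction, or attack from the lactone face. Fallback: setting out from 10, a Giese addition of the C3 radical to vinylboronic acid pinacol ester (C=CB1OC(C)(C)C(C)(C)O1) under (Me3Si)3SiH/AIBN, or Et3B/air at lower temperature, should give the exo 2-borylethyl compound F2. Buffered NaBO3·4H2O in THF/H2O then gives the primary alcohol F3, and Dess–Martin periodinane gives the aldehyde F4. Wittig olefination with isopropylidenetriphenylphosphorane (from isopropyltriphenylphosphonium iodide and KN(SiMe3)2, THF, −78 °C) comes back to the route at 12, bypassing 11 and step 6.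

Step 3. Enolization may occur on the isopropyl side, or the released methoxide may cleave the acyloxy ester or the enol lactone of the product. Fallback, building the lactone first and the acyl group second: setting out from 2, commercial tetronic acid (O=C1C=C(O)CO1) is C,C-diprenylated with 2, Et3N and catalytic Pd(PPh3)4 in THF to give 3,3-diprenylfuran-2,4(3H,5H)-dione F5; the palladium π-prenyl pathway should return any O-prenyl ether to the C-alkylated product. Aldol addition of its lithium enolate (LiN(SiMe3)2, THF, −78 °C) to isobutyraldehyde gives the β-hydroxy ketone F6 as a diastereomer mixture, and Dess–Martin periodinane oxidation comes back to the route at 7.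

Further compounds
F1 | step 4 | (1S,3S,5S)-4,4-dimethyl-1-(3-methylbut-2-en-1-yl)-5-(2-methylpropanoyl)-3-(phenylselanyl)-6-oxabicyclo[3.2.1]octane-7,8-dione | c1ccccc1[Se][C@H]1C[C@]2(CC=C(C)C)C(=O)O[C@@](C(=O)C(C)C)(C2=O)C1(C)C
F2 | step 5 | (1R,3R,5R)-4,4-dimethyl-1-(3-methylbut-2-en-1-yl)-5-(2-methylpropanoyl)-3-[2-(4,4,5,5-tetramethyl-1,3,2-dioxaborolan-2-yl)ethyl]-6-oxabicyclo[3.2.1]octane-7,8-dione | CC1(C)OB(CC[C@@H]2C[C@@]3(CC=C(C)C)C(=O)O[C@](C(=O)C(C)C)(C3=O)C2(C)C)OC1(C)C
F3 | step 5 | (1R,3S,5R)-3-(2-hydroxyethyl)-4,4-dimethyl-1-(3-methylbut-2-en-1-yl)-5-(2-methylpropanoyl)-6-oxabicyclo[3.2.1]octane-7,8-dione (same geometry as 11; the C3 descriptor changes by priority only) | OCC[C@@H]1C[C@@]2(CC=C(C)C)C(=O)O[C@](C(=O)C(C)C)(C2=O)C1(C)C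
F4 | step 5 | [(1R,3S,5R)-4,4-dimethyl-1-(3-methylbut-2-en-1-yl)-5-(2-methylpropanoyl)-7,8-dioxo-6-oxabicyclo[3.2.1]octan-3-yl]acetaldehyde | O=CC[C@@H]1C[C@@]2(CC=C(C)C)C(=O)O[C@](C(=O)C(C)C)(C2=O)C1(C)C
F5 | step 3 | 3,3-bis(3-methylbut-2-en-1-yl)furan-2,4(3H,5H)-dione | O=C1OCC(=O)C1(CC=C(C)C)CC=C(C)C
F6 | step 3 | 5-(1-hydroxy-2-methylpropyl)-3,3-bis(3-methylbut-2-en-1-yl)furan-2,4(3H,5H)-dione (racemic diastereomer mixture; both centres vanish on oxidation) | CC(C)C(O)C1OC(=O)C(CC=C(C)C)(CC=C(C)C)C1=O
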